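Everything rests on cutting the C1–Ca bond between ring C and the stereocentre, together with a temporary O–Cb bond from the C2 oxygen. In one operation a chiral dirhodium carbene, made from a ring C ortho-quinone diazide (diazo carbon C1, carbonyl C2, ester at C5), adds across a trisilylated ring A/ring B (E)-stilbene, forming C1–Ca and O–Cb and setting Ca. The step exploits the ortho and para oxygens of ring B (at B2 and B4), which polarise the alkene so that Ca is its nucleophilic end while Cb can carry the positive charge, and the adjacency of C1 and the C2 oxygen in ring C. Hydrogenolysis of O–Cb then restores the CH2; the ring D styryl arm is attached last at C5.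

Key step: step 9

Labels: Ca is the stereocentre, (S) in the target, and Cb is its CH2 neighbour. Ring A is the 4-hydroxy-3-methoxyphenyl group on Ca (A1 attached). Ring B is the 2,4-dihydroxyphenyl group on Cb (B1 attached). Ring C is the central ring (C1 on Ca, OH at C2, OMe at C3, styryl at C5). Ring D is the 3,5-dihydroxyphenyl ring. TBS is tert-butyldimethylsilyl.

Assumption: the sense of induction of the chiral dirhodium carboxylate on this untested pair cannot be predicted; a trial would establish which enantiomer of the catalyst gives (S)-Ca.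

Step 1
Reactants: 1 methyl vanillate (methyl 4-hydroxy-3-methoxybenzoate)
Product: 2 methyl 4-hydroxy-3-methoxy-5-nitrobenzoate
Conditions: HNO3 (65%, 1.1 equiv), AcOH, 0 °C to rt
Reagents that add atoms: nitric acid, O[N+](=O)[O-]
Why: Electrophilic aromatic nitration should go to the only free position ortho to the phenol (the future C1 of ring C), because the para position carries the ester.

Step 2
Reactants: 2 methyl 4-hydroxy-3-methoxy-5-nitrobenzoate
Product: 3 methyl 3-amino-4-hydroxy-5-methoxybenzoate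
Conditions: H2 (1 atm), 10% Pd/C, EtOAc–MeOH, rt
Reagents that add atoms: none
Why: Catalytic hydrogenation of an aromatic nitro group to the aniline is dependable and leaves the ester and the methyl ether alone.

Step 3
Reactants: 3 methyl 3-amino-4-hydroxy-5-methoxybenzoate
Product: 5 methyl 3-diazo-5-methoxy-4-oxocyclohexa-1,5-diene-1-carboxylate (ring C ortho-quinone diazide), via arenediazonium chloride 4 (not isolated)
Conditions: NaNO2 (1.05 equiv), 2 M aq. HCl, 0 °C; then NaHCO3 to pH 7, extraction into CH2Cl2; kept cold and dark, handled on small scale as a solution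
Reagents that add atoms: sodium nitrite, [Na+].[O-]N=O
Why: Diazotisation of the ortho-aminophenol gives the diazonium salt, whose phenol is acidified by the para ester and should lose its proton on neutralisation to give the neutral ortho-quinone diazide.

Step 4
Reactants: 6 vanillin (4-hydroxy-3-methoxybenzaldehyde)
Product: 7 4-(TBSO)-3-methoxybenzaldehyde
Conditions: TBSCl (1.2 equiv), imidazole (2.5 equiv), DMF, rt
Reagents that add atoms: tert-butyldimethylsilyl chloride, CC(C)(C)[Si](C)(C)Cl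
Why: Silylation of a phenol with a silyl chloride and imidazole is routine.

Step 5
Reactants: 7 4-(TBSO)-3-methoxybenzaldehyde
Product: 8 [4-(TBSO)-3-methoxyphenyl]methanol
Conditions: NaBH4, MeOH–THF, 0 °C
Reagents that add atoms: none
Why: Borohydride reduction of an aromatic aldehyde is fast at 0 °C, which spares the aryl silyl ether.

Step 6
Reactants: 8 [4-(TBSO)-3-methoxyphenyl]methanol
Product: 9 diethyl {[4-(TBSO)-3-methoxyphenyl]methyl}phosphonate
Conditions: P(OEt)3 (3 equiv), ZnI2 (1.5 equiv), THF, reflux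
Reagents that add atoms: triethyl phosphite, CCOP(OCC)OCC
Why: The ZnI2-mediated direct conversion of an electron-rich benzylic alcohol into its diethyl phosphonate (a Michaelis–Arbuzov-type process) should work well here and avoids the labile para-silyloxybenzyl halide.

Step 7
Reactants: 10 2,4-dihydroxybenzaldehyde
Product: 11 2,4-bis(TBSO)benzaldehyde
Conditions: TBSCl (2.5 equiv), imidazole (5 equiv), DMF, rt
Reagents that add atoms: tert-butyldimethylsilyl chloride, CC(C)(C)[Si](C)(C)Cl
Why: Double silylation of the two phenols under standard conditions, the hydrogen-bonded ortho phenol reacting more slowly but completely with excess reagent.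

Step 8
Reactants: 9 diethyl {[4-(TBSO)-3-methoxyphenyl]methyl}phosphonate; 11 2,4-bis(TBSO)benzaldehyde
Product: 12 (E)-1-[2,4-bis(TBSO)phenyl]-2-[4-(TBSO)-3-methoxyphenyl]ethene
Conditions: KN(SiMe3)2 (1.1 equiv), THF, −78 °C; then 11, −78 °C to rt
Reagents that add atoms: none
Why: Horner–Wadsworth–Emmons olefination of a benzylphosphonate anion with an aromatic aldehyde should give the (E)-stilbene, and the bulky amide base should not attack the aryl silyl ethers.

Step 9
Reactants: 5 methyl 3-diazo-5-methoxy-4-oxocyclohexa-1,5-diene-1-carboxylate; 12 (E)-1-[2,4-bis(TBSO)phenyl]-2-[4-(TBSO)-3-methoxyphenyl]ethene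
Product: 13 methyl (2S,3S)-2-[2,4-bis(TBSO)phenyl]-3-[4-(TBSO)-3-methoxyphenyl]-7-methoxy-2,3-dihydro-1-benzofuran-5-carboxylate (2,3-trans)
Conditions: Rh2(TCPTTL)4 (dirhodium tetrakis[N-tetrachlorophthaloyl-tert-leucinate], 2 mol%; the enantiomer that delivers (2S,3S)-13), 12 (1 equiv), 5 (2 equiv, added over 6 h), 4 Å molecular sieves, CH2Cl2, 0 °C to rt, dark
Reagents that add atoms: none
Why: Proposed new method: the dirhodium catalyst should expel N2 from 5 to give an electrophilic quinoid carbene at C1 (sharpened by the C5 ester), Ca of 12 should attack it to form C1–Ca and a zwitterion whose Cb cation is delocalised onto the B2 and B4 oxygens, and the rearomatised C2 phenoxide should then capture Cb; the closest known reaction type is the rhodium-catalysed formal (3+2) cycloaddition of cyclic 2-diazo-1,3-dicarbonyl compounds and diazonaphthoquinones with enol ethers and styrenes, which has not been shown with enantiocontrol for a simple benzoquinone diazide and a 1,2-diarylalkene. The dihydrofuran ring closes by 5-exo-trig attack of oxygen on the quinone-methide-like Cb. Ca is set under catalyst control, because C1–Ca forms while C1 still sits in the chiral carboxylate pocket, and Cb follows under substrate control as the 2,3-trans isomer, which keeps the two aryl groups apart and is erased later. The step needs regioselectivity (C1 to Ca, O to Cb), secured because ring B puts two oxygen lone pairs in conjugation with Cb whereas ring A offers only one to Ca, and because the B2 silyl ether crowds Cb. It also needs chemoselectivity for the alkene over arene C–H and ether oxygen, secured by bulky, weakly basic silyl ethers, while slow addition of 5 limits carbene dimerisation.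

Step 10
Reactants: 13 methyl (2S,3S)-2-[2,4-bis(TBSO)phenyl]-3-[4-(TBSO)-3-methoxyphenyl]-7-methoxy-2,3-dihydro-1-benzofuran-5-carboxylate
Product: 14 methyl 3-{(1S)-2-[2,4-bis(TBSO)phenyl]-1-[4-(TBSO)-3-methoxyphenyl]ethyl}-4-hydroxy-5-methoxybenzoate
Conditions: H2 (1–3 atm), 10% Pd/C, EtOAc, rt
Reagents that add atoms: none
Why: Catalytic hydrogenolysis of a benzylic C–O bond should cleave O–Cb, a benzyl aryl ether with an ester-bearing phenoxide as leaving group, turning Cb into CH2 while Ca is not involved and keeps its configuration.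

Step 11
Reactants: 14 methyl 3-{(1S)-2-[2,4-bis(TBSO)phenyl]-1-[4-(TBSO)-3-methoxyphenyl]ethyl}-4-hydroxy-5-methoxybenzoate
Product: 15 methyl 3-{(1S)-2-[2,4-bis(TBSO)phenyl]-1-[4-(TBSO)-3-methoxyphenyl]ethyl}-4-(TBSO)-5-methoxybenzoate
Conditions: TBSOTf (1.5 equiv), 2,6-lutidine (3 equiv), CH2Cl2, 0 °C
Reagents that add atoms: tert-butyldimethylsilyl trifluoromethanesulfonate, CC(C)(C)[Si](C)(C)OS(=O)(=O)C(F)(F)F
Why: Silylation with the silyl triflate should overcome the hindrance of the 2,6-disubstituted C2 phenol.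

Step 12
Reactants: 15 methyl 3-{(1S)-2-[2,4-bis(TBSO)phenyl]-1-[4-(TBSO)-3-methoxyphenyl]ethyl}-4-(TBSO)-5-methoxybenzoate
Product: 16 (3-{(1S)-2-[2,4-bis(TBSO)phenyl]-1-[4-(TBSO)-3-methoxyphenyl]ethyl}-4-(TBSO)-5-methoxyphenyl)methanol
Conditions: i-Bu2AlH (2.5 equiv), CH2Cl2, −78 to 0 °C; aq. KNaC4H4O6 (potassium sodium tartrate) work-up
Reagents that add atoms: none
Why: Hydride reduction of the benzoate ester to the primary alcohol with i-Bu2AlH is standard and tolerates aryl silyl ethers.

Step 13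
Reactants: 16 (3-{(1S)-2-[2,4-bis(TBSO)phenyl]-1-[4-(TBSO)-3-methoxyphenyl]ethyl}-4-(TBSO)-5-methoxyphenyl)methanol
Product: 17 3-{(1S)-2-[2,4-bis(TBSO)phenyl]-1-[4-(TBSO)-3-methoxyphenyl]ethyl}-4-(TBSO)-5-methoxybenzaldehyde
Conditions: activated MnO2 (15 equiv), CH2Cl2, rt
Reagents that add atoms: none
Why: MnO2 oxidation of a benzylic alcohol stops cleanly at the aldehyde under neutral conditions.

Step 14
Reactants: 18 methyl 3,5-dihydroxybenzoate
Product: 19 methyl 3,5-bis(TBSO)benzoate
Conditions: TBSCl (2.5 equiv), imidazole (5 equiv), DMF, rt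
Reagents that add atoms: tert-butyldimethylsilyl chloride, CC(C)(C)[Si](C)(C)Cl
Why: Standard silylation of two unhindered phenols.

Step 15
Reactants: 19 methyl 3,5-bis(TBSO)benzoate
Product: 20 [3,5-bis(TBSO)phenyl]methanol
Conditions: i-Bu2AlH (2.5 equiv), CH2Cl2, −78 to 0 °C; aq. KNaC4H4O6 work-up
Reagents that add atoms: none
Why: Hydride reduction of the ester to the benzylic alcohol, with the aryl silyl ethers inert to i-Bu2AlH.

Step 16
Reactants: 20 [3,5-bis(TBSO)phenyl]methanol
Product: 21 diethyl {[3,5-bis(TBSO)phenyl]methyl}phosphonate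
Conditions: P(OEt)3 (3 equiv), ZnI2 (1.5 equiv), toluene, reflux
Reagents that add atoms: triethyl phosphite, CCOP(OCC)OCC
Why: The same ZnI2-mediated direct phosphonylation of a benzylic alcohol (Michaelis–Arbuzov type), run hotter because the meta oxygens do not activate the benzylic position.

Step 17
Reactants: 17 3-{(1S)-2-[2,4-bis(TBSO)phenyl]-1-[4-(TBSO)-3-methoxyphenyl]ethyl}-4-(TBSO)-5-methoxybenzaldehyde; 21 diethyl {[3,5-bis(TBSO)phenyl]methyl}phosphonate
Product: 22 hexakis-TBS ether of the target, (S) at Ca and (E) at the alkene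
Conditions: KN(SiMe3)2 (1.2 equiv), 21 (1.3 equiv), THF, −78 °C; then 17, −78 °C to rt
Reagents that add atoms: none
Why: Horner–Wadsworth–Emmons olefination should give the (E)-stilbene, and Ca should hold its configuration because its hydrogen is not conjugated with the formyl group and is far less acidic than the phosphonate.

Step 18
Reactants: 22 hexakis-TBS ether of the target
Product: 23 4-[(2S)-2-{5-[(E)-2-(3,5-dihydroxyphenyl)ethenyl]-2-hydroxy-3-methoxyphenyl}-2-(4-hydroxy-3-methoxyphenyl)ethyl]benzene-1,3-diol (CNP0254096.1)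
Conditions: Bu4NF (7 equiv), AcOH (7 equiv), THF, 0 °C to rt, under argon
Reagents that add atoms: none
Why: Fluoride desilylation of aryl silyl ethers, buffered with acetic acid so that the oxidation-prone polyphenolic stilbene is never exposed to free phenoxide.

Compound list

1 | methyl vanillate (methyl 4-hydroxy-3-methoxybenzoate) | COC(=O)c1ccc(O)c(OC)c1 | starting material
2 | methyl 4-hydroxy-3-methoxy-5-nitrobenzoate | COC(=O)c1cc(OC)c(O)c([N+](=O)[O-])c1 | intermediate
3 | methyl 3-amino-4-hydroxy-5-methoxybenzoate | COC(=O)c1cc(N)c(O)c(OC)c1 | intermediate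
4 | 2-hydroxy-3-methoxy-5-(methoxycarbonyl)benzenediazonium chloride | COC(=O)c1cc(OC)c(O)c([N+]#N)c1.[Cl-] | intermediate
5 | methyl 3-diazo-5-methoxy-4-oxocyclohexa-1,5-diene-1-carboxylate | COC1=CC(C(=O)OC)=CC(=[N+]=[N-])C1=O | intermediate
6 | vanillin | COc1cc(C=O)ccc1O | starting material
7 | 4-(TBSO)-3-methoxybenzaldehyde | COc1cc(C=O)ccc1O[Si](C)(C)C(C)(C)C | intermediate
8 | [4-(TBSO)-3-methoxyphenyl]methanol | COc1cc(CO)ccc1O[Si](C)(C)C(C)(C)C | intermediate
9 | diethyl {[4-(TBSO)-3-methoxyphenyl]methyl}phosphonate | CCOP(=O)(Cc1ccc(O[Si](C)(C)C(C)(C)C)c(OC)c1)OCC | intermediate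
10 | 2,4-dihydroxybenzaldehyde | O=Cc1ccc(O)cc1O | starting material
11 | 2,4-bis(TBSO)benzaldehyde | O=Cc1ccc(O[Si](C)(C)C(C)(C)C)cc1O[Si](C)(C)C(C)(C)C | intermediate
12 | (E)-1-[2,4-bis(TBSO)phenyl]-2-[4-(TBSO)-3-methoxyphenyl]ethene | COc1cc(/C=C/c2ccc(O[Si](C)(C)C(C)(C)C)cc2O[Si](C)(C)C(C)(C)C)ccc1O[Si](C)(C)C(C)(C)C | intermediate
13 | methyl (2S,3S)-2-[2,4-bis(TBSO)phenyl]-3-[4-(TBSO)-3-methoxyphenyl]-7-methoxy-2,3-dihydro-1-benzofuran-5-carboxylate | COc1cc([C@H]2c3cc(C(=O)OC)cc(OC)c3O[C@@H]2c2ccc(O[Si](C)(C)C(C)(C)C)cc2O[Si](C)(C)C(C)(C)C)ccc1O[Si](C)(C)C(C)(C)C | intermediate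
14 | methyl 3-{(1S)-2-[2,4-bis(TBSO)phenyl]-1-[4-(TBSO)-3-methoxyphenyl]ethyl}-4-hydroxy-5-methoxybenzoate | COc1cc([C@H](Cc2ccc(O[Si](C)(C)C(C)(C)C)cc2O[Si](C)(C)C(C)(C)C)c2cc(C(=O)OC)cc(OC)c2O)ccc1O[Si](C)(C)C(C)(C)C | intermediate
15 | methyl 3-{(1S)-2-[2,4-bis(TBSO)phenyl]-1-[4-(TBSO)-3-methoxyphenyl]ethyl}-4-(TBSO)-5-methoxybenzoate | COc1cc([C@H](Cc2ccc(O[Si](C)(C)C(C)(C)C)cc2O[Si](C)(C)C(C)(C)C)c2cc(C(=O)OC)cc(OC)c2O[Si](C)(C)C(C)(C)C)ccc1O[Si](C)(C)C(C)(C)C | intermediate
16 | (3-{(1S)-2-[2,4-bis(TBSO)phenyl]-1-[4-(TBSO)-3-methoxyphenyl]ethyl}-4-(TBSO)-5-methoxyphenyl)methanol | COc1cc([C@H](Cc2ccc(O[Si](C)(C)C(C)(C)C)cc2O[Si](C)(C)C(C)(C)C)c2cc(CO)cc(OC)c2O[Si](C)(C)C(C)(C)C)ccc1O[Si](C)(C)C(C)(C)C | intermediate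
17 | 3-{(1S)-2-[2,4-bis(TBSO)phenyl]-1-[4-(TBSO)-3-methoxyphenyl]ethyl}-4-(TBSO)-5-methoxybenzaldehyde | COc1cc([C@H](Cc2ccc(O[Si](C)(C)C(C)(C)C)cc2O[Si](C)(C)C(C)(C)C)c2cc(C=O)cc(OC)c2O[Si](C)(C)C(C)(C)C)ccc1O[Si](C)(C)C(C)(C)C | intermediate
18 | methyl 3,5-dihydroxybenzoate | COC(=O)c1cc(O)cc(O)c1 | starting material
19 | methyl 3,5-bis(TBSO)benzoate | COC(=O)c1cc(O[Si](C)(C)C(C)(C)C)cc(O[Si](C)(C)C(C)(C)C)c1 | intermediate
20 | [3,5-bis(TBSO)phenyl]methanol | OCc1cc(O[Si](C)(C)C(C)(C)C)cc(O[Si](C)(C)C(C)(C)C)c1 | intermediate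
21 | diethyl {[3,5-bis(TBSO)phenyl]methyl}phosphonate | CCOP(=O)(Cc1cc(O[Si](C)(C)C(C)(C)C)cc(O[Si](C)(C)C(C)(C)C)c1)OCC | intermediate
22 | hexakis-TBS ether of the target, (S) at Ca, (E)-alkene | COc1cc([C@H](Cc2ccc(O[Si](C)(C)C(C)(C)C)cc2O[Si](C)(C)C(C)(C)C)c2cc(/C=C/c3cc(O[Si](C)(C)C(C)(C)C)cc(O[Si](C)(C)C(C)(C)C)c3)cc(OC)c2O[Si](C)(C)C(C)(C)C)ccc1O[Si](C)(C)C(C)(C)C | intermediate
23 | 4-[(2S)-2-{5-[(E)-2-(3,5-dihydroxyphenyl)ethenyl]-2-hydroxy-3-methoxyphenyl}-2-(4-hydroxy-3-methoxyphenyl)ethyl]benzene-1,3-diol (CNP0254096.1) | COc1cc([C@H](Cc2ccc(O)cc2O)c2cc(/C=C/c3cc(O)cc(O)c3)cc(OC)c2O)ccc1O | target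

Total step count: 18.
Longest linear sequence: 11 steps (from vanillin 6: steps 4, 5, 6, 8, 9, 10, 11, 12, 13, 17, 18).

Steps most likely to fail

1. Step 9 (Proposed new method). The carbene may be consumed by dimerisation or by attack on the electron-rich arenes before the trans-disubstituted alkene reacts, and facial selectivity at Ca or the sense of addition across Ca/Cb may be poor. The fallback uses known chemistry, the enantioselective intramolecular C–H insertion of a diaryl (donor/donor) rhodium carbene into a benzyl ether. It sets out from 1, with 7 and 11 as the other building blocks, and comes back at 14.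
   - Methyl vanillate 1 would be iodinated ortho to the phenol (N-iodosuccinimide, cat. CF3CO2H, MeCN) to methyl 4-hydroxy-3-iodo-5-methoxybenzoate F1.
   - Aldehyde 11 would be reduced (NaBH4) to [2,4-bis(TBSO)phenyl]methanol F2.
   - A Mitsunobu etherification (PPh3, diisopropyl azodicarboxylate, THF) would join the two as methyl 4-{[2,4-bis(TBSO)phenyl]methoxy}-3-iodo-5-methoxybenzoate F3.
   - Iodine–magnesium exchange of F3 (i-PrMgCl·LiCl, THF, −40 °C, which the ester tolerates) and addition to aldehyde 7 would give the racemic diarylmethanol methyl 4-{[2,4-bis(TBSO)phenyl]methoxy}-3-{[4-(TBSO)-3-methoxyphenyl](hydroxy)methyl}-5-methoxybenzoate F4.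
   - MnO2 would oxidise it to the diaryl ketone methyl 4-{[2,4-bis(TBSO)phenyl]methoxy}-3-[4-(TBSO)-3-methoxybenzoyl]-5-methoxybenzoate F5.
   - Condensation with acetic acid-buffered hydrazine (N2H4·H2O, AcOH, EtOH, warm), under which the ester should not undergo hydrazinolysis, would give the hydrazone F6.
   - MnO2 oxidation would give the diaryldiazomethane F7, used at once.
   - Rh2(S-PTAD)4 (dirhodium tetrakis[(S)-1-adamantyl(phthalimido)acetate]), or its enantiomer, whichever delivers 3S, would insert the carbene into the OCH2 group that carries ring B, at 0 °C in CH2Cl2. This should give the 2,3-cis-dihydrobenzofuran methyl (2R,3S)-2-[2,4-bis(TBSO)phenyl]-3-[4-(TBSO)-3-methoxyphenyl]-7-methoxy-2,3-dihydro-1-benzofuran-5-carboxylate F8 with Ca set.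
   - Hydrogenolysis as in step 10 removes the Cb stereocentre and gives 14.

2. Step 10. Hydrogenolysis may stall at the crowded secondary benzylic ether, or the configuration at Ca may erode through elimination toward Ca followed by re-hydrogenation on the metal. The fallback replaces surface hydrogenolysis by ionic hydrogenation, from 13 back to 14: CF3CO2H ionises O–Cb to the ring B-stabilised benzylic cation, which takes hydride from Et3SiH (excess, CH2Cl2, −40 to 0 °C). Aryl silyl ethers and the ester should survive, and excess silane should outrun proton loss from Ca. No compound outside the list is formed (F0).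

3. Step 8. The silyl group ortho to the formyl group of 11 may migrate to, or be lost through, the alkoxide adduct, which would stall the olefination. The fallback makes the same alkene by a Mizoroki–Heck coupling that involves no oxyanion; it sets out from 11 and comes back at 12.
   - Wittig methylenation of 11 (Ph3PCH3Br, KN(SiMe3)2, THF) would give 1-ethenyl-2,4-bis(TBSO)benzene F9.
   - Commercial 4-bromo-2-methoxyphenol would be silylated (TBSCl, imidazole) to (4-bromo-2-methoxyphenoxy)(tert-butyl)dimethylsilane F10.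
   - Coupling with Pd2(dba)3, [HP(t-Bu)3]BF4 and Cy2NMe in dioxane at 60–80 °C should arylate the terminal carbon of F9 and give the (E)-stilbene 12.

Further compounds

F1 | step 9 | methyl 4-hydroxy-3-iodo-5-methoxybenzoate | COC(=O)c1cc(I)c(O)c(OC)c1
F2 | step 9 | [2,4-bis(TBSO)phenyl]methanol | OCc1ccc(O[Si](C)(C)C(C)(C)C)cc1O[Si](C)(C)C(C)(C)C
F3 | step 9 | methyl 4-{[2,4-bis(TBSO)phenyl]methoxy}-3-iodo-5-methoxybenzoate | COC(=O)c1cc(I)c(OCc2ccc(O[Si](C)(C)C(C)(C)C)cc2O[Si](C)(C)C(C)(C)C)c(OC)c1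
F4 | step 9 | methyl 4-{[2,4-bis(TBSO)phenyl]methoxy}-3-{[4-(TBSO)-3-methoxyphenyl](hydroxy)methyl}-5-methoxybenzoate (racemic carbinol) | COC(=O)c1cc(C(O)c2ccc(O[Si](C)(C)C(C)(C)C)c(OC)c2)c(OCc2ccc(O[Si](C)(C)C(C)(C)C)cc2O[Si](C)(C)C(C)(C)C)c(OC)c1
F5 | step 9 | methyl 4-{[2,4-bis(TBSO)phenyl]methoxy}-3-[4-(TBSO)-3-methoxybenzoyl]-5-methoxybenzoate | COC(=O)c1cc(C(=O)c2ccc(O[Si](C)(C)C(C)(C)C)c(OC)c2)c(OCc2ccc(O[Si](C)(C)C(C)(C)C)cc2O[Si](C)(C)C(C)(C)C)c(OC)c1
F6 | step 9 | hydrazone of F5 | COC(=O)c1cc(C(=NN)c2ccc(O[Si](C)(C)C(C)(C)C)c(OC)c2)c(OCc2ccc(O[Si](C)(C)C(C)(C)C)cc2O[Si](C)(C)C(C)(C)C)c(OC)c1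
F7 | step 9 | diaryldiazomethane from F6 | COC(=O)c1cc(C(=[N+]=[N-])c2ccc(O[Si](C)(C)C(C)(C)C)c(OC)c2)c(OCc2ccc(O[Si](C)(C)C(C)(C)C)cc2O[Si](C)(C)C(C)(C)C)c(OC)c1
F8 | step 9 | methyl (2R,3S)-2-[2,4-bis(TBSO)phenyl]-3-[4-(TBSO)-3-methoxyphenyl]-7-methoxy-2,3-dihydro-1-benzofuran-5-carboxylate (2,3-cis) | COc1cc([C@H]2c3cc(C(=O)OC)cc(OC)c3O[C@H]2c2ccc(O[Si](C)(C)C(C)(C)C)cc2O[Si](C)(C)C(C)(C)C)ccc1O[Si](C)(C)C(C)(C)C
F0 | step 10 | none | none
F9 | step 8 | 1-ethenyl-2,4-bis(TBSO)benzene | C=Cc1ccc(O[Si](C)(C)C(C)(C)C)cc1O[Si](C)(C)C(C)(C)C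
F10 | step 8 | (4-bromo-2-methoxyphenoxy)(tert-butyl)dimethylsilane | COc1cc(Br)ccc1O[Si](C)(C)C(C)(C)C
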